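**Strategy.** With carotenoid numbering, the ε-ring (C1–C6) is disconnected at C2–C3 and at C4=C5, which removes C3–C4 as a vinyl unit. The key step is a photoredox decarboxylative Schweizer-type annulation: a primary C2 radical from an open-chain δ-keto carboxylate adds to vinyltriphenylphosphonium bromide, the α-phosphonio radical is reduced to an ylide, and intramolecular Wittig olefination of the C5 methyl ketone closes the cyclohexene. It exploits the methyl-bearing trisubstituted C4=C5 alkene flanked by the C3–C4 ethano bridge and the gem-dimethyl C1. C6 is set beforehand by auxiliary-controlled alkylation; the ring is advanced to (R)-α-ionone and a C15 phosphonium salt, then joined by two Wittig reactions to the C10 dialdehyde and farnesyl phosphonium.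

Key step: step 7

Remark on the chemistry: each Wittig step is assumed to give an E/Z mixture at the new disubstituted double bond, which is equilibrated to all-E by catalytic iodine, as is usual for conjugated carotenoid polyenes; carotenoid numbering is used for atoms throughout.

Step 1
Reactants: 1 3,3-dimethylglutaric anhydride
Product: 2 5-tert-butoxy-3,3-dimethyl-5-oxopentanoic acid
Conditions: t-BuOH (3 equiv), DMAP (cat.), N-hydroxysuccinimide (cat.), Et3N (cat.), toluene, reflux
Reagents that add atoms: tert-butanol, CC(C)(C)O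
Why: Nucleophile-catalysed alcoholysis of a symmetrical cyclic anhydride should give the half-ester directly, since both carbonyl groups are equivalent.

Step 2
Reactants: 2 5-tert-butoxy-3,3-dimethyl-5-oxopentanoic acid; 3 (4R)-4-benzyl-1,3-oxazolidin-2-one
Product: 5 tert-butyl 5-[(4R)-4-benzyl-2-oxo-1,3-oxazolidin-3-yl]-3,3-dimethyl-5-oxopentanoate, via mixed pivalic anhydride 4 (not isolated)
Conditions: PivCl, Et3N, THF, −20 °C; then 3, LiCl, −20 °C → rt
Reagents that add atoms: none
Why: N-Acylation of the oxazolidinone through the mixed pivalic anhydride, which should be attacked at the less hindered non-pivaloyl carbonyl, with LiCl/Et3N activating the auxiliary without strong base.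

Step 3
Reactants: 5 tert-butyl 5-[(4R)-4-benzyl-2-oxo-1,3-oxazolidin-3-yl]-3,3-dimethyl-5-oxopentanoate
Product: 7 tert-butyl (4S)-4-[(benzyloxy)methyl]-5-[(4R)-4-benzyl-2-oxo-1,3-oxazolidin-3-yl]-3,3-dimethyl-5-oxopentanoate, via chlorotitanium Z-enolate 6 (not isolated)
Conditions: TiCl4 (1.05 equiv), i-Pr2NEt (1.1 equiv), CH2Cl2, 0 °C; then BnOCH2Cl, 0 °C, short reaction time
Reagents that add atoms: benzyl chloromethyl ether, ClCOCc1ccccc1
Why: Auxiliary-controlled (Evans) alkylation in which the chelated Z-enolate is attacked by the oxocarbenium-like electrophile on the face opposite the C4 benzyl group of the (R)-auxiliary, setting C6 as S in 7; only the far more acidic imide is enolised, not the tert-butyl ester.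

Step 4
Reactants: 7 tert-butyl (4S)-4-[(benzyloxy)methyl]-5-[(4R)-4-benzyl-2-oxo-1,3-oxazolidin-3-yl]-3,3-dimethyl-5-oxopentanoate
Product: 8 tert-butyl (4S)-4-[(benzyloxy)methyl]-5-(ethylsulfanyl)-3,3-dimethyl-5-oxopentanoate
Conditions: EtSH, n-BuLi, THF, 0 °C; then 7, 0 °C → rt; aq. NH4Cl
Reagents that add atoms: ethanethiol (as lithium ethanethiolate), CCS
Why: Thiolysis of the N-acyloxazolidinone by a soft, weakly basic thiolate should cleave the exocyclic carbonyl without epimerising C6 and leave the tert-butyl ester untouched.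

Step 5
Reactants: 8 tert-butyl (4S)-4-[(benzyloxy)methyl]-5-(ethylsulfanyl)-3,3-dimethyl-5-oxopentanoate
Product: 9 tert-butyl (4S)-4-[(benzyloxy)methyl]-3,3-dimethyl-5-oxohexanoate
Conditions: MeZnCl (2.5 equiv), PdCl2(PPh3)2 (5 mol %), THF/toluene, rt
Reagents that add atoms: methylzinc chloride, C[Zn]Cl
Why: Fukuyama coupling, in which Pd inserts into the C(O)–S bond and accepts methyl from zinc, should stop at the methyl ketone, tolerate ester and benzyl ether, and involve no base that could epimerise C6.

Step 6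
Reactants: 9 tert-butyl (4S)-4-[(benzyloxy)methyl]-3,3-dimethyl-5-oxohexanoate
Product: 10 (4S)-4-[(benzyloxy)methyl]-3,3-dimethyl-5-oxohexanoic acid
Conditions: TFA/CH2Cl2 (1:4), 0 °C → rt
Reagents that add atoms: none
Why: Acidolysis of the tert-butyl ester (E1 loss of isobutene) frees the acid under non-basic conditions that should not affect the α-stereocentre or the benzyl ether.

Step 7
Reactants: 10 (4S)-4-[(benzyloxy)methyl]-3,3-dimethyl-5-oxohexanoic acid; 11 vinyltriphenylphosphonium bromide
Product: 14 ({[(1R)-2,6,6-trimethylcyclohex-2-en-1-yl]methoxy}methyl)benzene, via caesium carboxylate 12 (not isolated), via phosphonium ylide 13 (not isolated)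
Conditions: Cs2CO3 (0.5 equiv), MeOH, then evaporation and toluene azeotrope; 11 (2 equiv), Ir[dF(CF3)ppy]2(dtbbpy)PF6 (1 mol %), 4 Å MS, degassed DMSO, blue LEDs, 25 °C
Reagents that add atoms: none
Why: Proposed new method: the excited Ir(III) photocatalyst should oxidise carboxylate 12, CO2 is lost, and the primary C2 radical adds to the CH2 terminus of the vinylphosphonium cation (C2–C3 bond); the α-phosphonio radical is then reduced by Ir(II) to ylide 13 (radical–polar crossover), which olefinates the methyl ketone intramolecularly (C4=C5 bond) with loss of Ph3P=O, so the sequence is redox-neutral and needs no external base. The closest known reaction types are the Schweizer annulation (anionic nucleophile plus vinylphosphonium salt, then intramolecular Wittig reaction on a methyl ketone) and photoredox decarboxylative Giese additions that end in radical–polar crossover. The six-membered ring closes by 6-exo-trig attack of the ylide carbon on the C5 carbonyl, followed by oxaphosphetane cycloreversion that leaves the alkene endocyclic. No new stereocentre is formed; C6 is carried over from 10 and is protected from enolisation by the adjacent quaternary C1 and the absence of added base. The step needs intermolecular radical addition to outrun 1,5-hydrogen transfer from the acetyl methyl group and olefination to outrun proton transfer to the ylide; the polarity match of a nucleophilic alkyl radical with a cationic acceptor used in excess, the gem-dimethyl (Thorpe–Ingold) bias for ring closure, and strictly aprotic conditions are meant to secure both.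

Step 8
Reactants: 14 ({[(1R)-2,6,6-trimethylcyclohex-2-en-1-yl]methoxy}methyl)benzene
Product: 15 [(1R)-2,6,6-trimethylcyclohex-2-en-1-yl]methanol ((R)-α-cyclogeraniol)
Conditions: Li, NH3(l)/THF, −78 °C; then NH4Cl
Reagents that add atoms: none
Why: Dissolving-metal (Birch-type) cleavage of the benzylic C–O bond should leave the isolated trisubstituted alkene and the homoallylic C–O bond intact.

Step 9
Reactants: 15 [(1R)-2,6,6-trimethylcyclohex-2-en-1-yl]methanol
Product: 16 (1R)-2,6,6-trimethylcyclohex-2-ene-1-carbaldehyde ((R)-α-cyclocitral)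
Conditions: Dess–Martin periodinane, NaHCO3, CH2Cl2, 0 °C → rt
Reagents that add atoms: none
Why: Dess–Martin oxidation under buffered, non-basic conditions should give the β,γ-unsaturated aldehyde without epimerisation at C6 or migration of the alkene into conjugation.

Step 10
Reactants: 16 (1R)-2,6,6-trimethylcyclohex-2-ene-1-carbaldehyde; 17 1-(triphenyl-λ5-phosphanylidene)propan-2-one
Product: 18 (3E)-4-[(1R)-2,6,6-trimethylcyclohex-2-en-1-yl]but-3-en-2-one ((R)-α-ionone)
Conditions: toluene, 90 °C
Reagents that add atoms: none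
Why: Wittig olefination with a stabilised, essentially non-basic ylide should give the (E)-enone and avoid enolisation of the sensitive aldehyde.

Step 11
Reactants: 18 (3E)-4-[(1R)-2,6,6-trimethylcyclohex-2-en-1-yl]but-3-en-2-one
Product: 19 (4E)-3-methyl-5-[(1R)-2,6,6-trimethylcyclohex-2-en-1-yl]penta-1,4-dien-3-ol (mixture of carbinol epimers)
Conditions: CH2=CHMgBr, THF, −20 → 0 °C; aq. NH4Cl
Reagents that add atoms: vinylmagnesium bromide, C=C[Mg]Br
Why: Grignard 1,2-addition to the enone carbonyl gives the tertiary bis-allylic alcohol; the new carbinol centre forms unselectively and is erased in step 12.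

Step 12
Reactants: 19 (4E)-3-methyl-5-[(1R)-2,6,6-trimethylcyclohex-2-en-1-yl]penta-1,4-dien-3-ol
Product: 20 [(2E,4E)-3-methyl-5-[(1R)-2,6,6-trimethylcyclohex-2-en-1-yl]penta-2,4-dien-1-yl]triphenylphosphonium bromide
Conditions: Ph3P·HBr, MeOH, rt
Reagents that add atoms: triphenylphosphine hydrobromide, [Br-].c1ccc([PH+](c2ccccc2)c2ccccc2)cc1
Why: Acid ionises the tertiary alcohol to a pentadienyl cation that triphenylphosphine should capture at the unhindered primary terminus (SN1′-type allylic transposition), giving the conjugated (2E,4E) salt with C6 untouched.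

Step 13
Reactants: 20 C15 phosphonium bromide; 21 (2E,4E,6E)-2,7-dimethylocta-2,4,6-trienedial
Product: 23 (2E,4E,6E,8E,10E,12E)-2,7,11-trimethyl-13-[(1R)-2,6,6-trimethylcyclohex-2-en-1-yl]trideca-2,4,6,8,10,12-hexaenal, via C15 ylide 22 (not isolated)
Conditions: 21 (3 equiv), NaOMe, MeOH/CH2Cl2, 0 °C → rt; then cat. I2, CH2Cl2, daylight
Reagents that add atoms: none
Why: Wittig olefination of one formyl group of the symmetrical dialdehyde used in excess builds C11=C12, and iodine-catalysed equilibration should convert the Z-isomer at the new disubstituted alkene into the all-E polyenal.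

Step 14
Reactants: 24 (2E,6E)-1-bromo-3,7,11-trimethyldodeca-2,6,10-triene ((E,E)-farnesyl bromide); 25 triphenylphosphine
Product: 26 [(2E,6E)-3,7,11-trimethyldodeca-2,6,10-trien-1-yl]triphenylphosphonium bromide
Conditions: toluene, rt, dark
Reagents that add atoms: none
Why: SN2 quaternisation of triphenylphosphine by the primary allylic bromide should proceed without allylic transposition, so both E-trisubstituted alkenes are retained.

Step 15
Reactants: 26 farnesyltriphenylphosphonium bromide; 23 C25 polyenal
Product: 28 (6R)-7′,8′-dihydro-ε,ψ-carotene (α-zeacarotene), via farnesylidene ylide 27 (not isolated)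
Conditions: n-BuLi, THF, −78 °C; then 23, −78 °C → rt; then cat. I2, hexane/benzene, daylight, under argon
Reagents that add atoms: none
Why: Wittig olefination of the polyenal with the allylic ylide forms C11′=C12′, and iodine-catalysed equilibration of the conjugated polyene should give the all-E carotene while the isolated alkenes and the C6 stereocentre are unaffected.

**Compound list**

1 | 3,3-dimethylglutaric anhydride | CC1(C)CC(=O)OC(=O)C1 | starting material
2 | 5-tert-butoxy-3,3-dimethyl-5-oxopentanoic acid | CC(C)(C)OC(=O)CC(C)(C)CC(=O)O | intermediate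
3 | (4R)-4-benzyl-1,3-oxazolidin-2-one | O=C1N[C@H](Cc2ccccc2)CO1 | starting material
4 | 5-tert-butoxy-3,3-dimethyl-5-oxopentanoic pivalic anhydride | CC(C)(C)OC(=O)CC(C)(C)CC(=O)OC(=O)C(C)(C)C | intermediate
5 | tert-butyl 5-[(4R)-4-benzyl-2-oxo-1,3-oxazolidin-3-yl]-3,3-dimethyl-5-oxopentanoate | CC(C)(C)OC(=O)CC(C)(C)CC(=O)N1[C@H](Cc2ccccc2)COC1=O | intermediate
6 | chlorotitanium (Z)-enolate of 5 | CC(C)(C)OC(=O)CC(C)(C)/C=C(\O[Ti](Cl)(Cl)Cl)N1[C@H](Cc2ccccc2)COC1=O | intermediate
7 | tert-butyl (4S)-4-[(benzyloxy)methyl]-5-[(4R)-4-benzyl-2-oxo-1,3-oxazolidin-3-yl]-3,3-dimethyl-5-oxopentanoate | CC(C)(C)OC(=O)CC(C)(C)[C@@H](COCc1ccccc1)C(=O)N1[C@H](Cc2ccccc2)COC1=O | intermediate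
8 | tert-butyl (4S)-4-[(benzyloxy)methyl]-5-(ethylsulfanyl)-3,3-dimethyl-5-oxopentanoate | CCSC(=O)[C@H](COCc1ccccc1)C(C)(C)CC(=O)OC(C)(C)C | intermediate
9 | tert-butyl (4S)-4-[(benzyloxy)methyl]-3,3-dimethyl-5-oxohexanoate | CC(=O)[C@H](COCc1ccccc1)C(C)(C)CC(=O)OC(C)(C)C | intermediate
10 | (4S)-4-[(benzyloxy)methyl]-3,3-dimethyl-5-oxohexanoic acid | CC(=O)[C@H](COCc1ccccc1)C(C)(C)CC(=O)O | intermediate
11 | vinyltriphenylphosphonium bromide | C=C[P+](c1ccccc1)(c1ccccc1)c1ccccc1.[Br-] | starting material
12 | caesium (4S)-4-[(benzyloxy)methyl]-3,3-dimethyl-5-oxohexanoate | CC(=O)[C@H](COCc1ccccc1)C(C)(C)CC(=O)[O-].[Cs+] | intermediate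
13 | (3S)-3-[(benzyloxy)methyl]-4,4-dimethyl-7-(triphenyl-λ5-phosphanylidene)heptan-2-one | CC(=O)[C@H](COCc1ccccc1)C(C)(C)CCC=P(c1ccccc1)(c1ccccc1)c1ccccc1 | intermediate
14 | ({[(1R)-2,6,6-trimethylcyclohex-2-en-1-yl]methoxy}methyl)benzene | C(OCc1ccccc1)[C@H]1C(C)=CCCC1(C)C | intermediate
15 | [(1R)-2,6,6-trimethylcyclohex-2-en-1-yl]methanol | OC[C@H]1C(C)=CCCC1(C)C | intermediate
16 | (1R)-2,6,6-trimethylcyclohex-2-ene-1-carbaldehyde | O=C[C@H]1C(C)=CCCC1(C)C | intermediate
17 | 1-(triphenyl-λ5-phosphanylidene)propan-2-one | CC(=O)C=P(c1ccccc1)(c1ccccc1)c1ccccc1 | starting material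
18 | (3E)-4-[(1R)-2,6,6-trimethylcyclohex-2-en-1-yl]but-3-en-2-one | CC(=O)/C=C/[C@H]1C(C)=CCCC1(C)C | intermediate
19 | (4E)-3-methyl-5-[(1R)-2,6,6-trimethylcyclohex-2-en-1-yl]penta-1,4-dien-3-ol | C=CC(C)(O)/C=C/[C@H]1C(C)=CCCC1(C)C | intermediate
20 | [(2E,4E)-3-methyl-5-[(1R)-2,6,6-trimethylcyclohex-2-en-1-yl]penta-2,4-dien-1-yl]triphenylphosphonium bromide | C/C(=C\C[P+](c1ccccc1)(c1ccccc1)c1ccccc1)/C=C/[C@H]1C(C)=CCCC1(C)C.[Br-] | intermediate
21 | (2E,4E,6E)-2,7-dimethylocta-2,4,6-trienedial | O=C/C(C)=C/C=C/C=C(\C)C=O | starting material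
22 | {(2E,4E)-3-methyl-5-[(1R)-2,6,6-trimethylcyclohex-2-en-1-yl]penta-2,4-dien-1-ylidene}triphenyl-λ5-phosphane | C/C(=C\C=P(c1ccccc1)(c1ccccc1)c1ccccc1)/C=C/[C@H]1C(C)=CCCC1(C)C | intermediate
23 | (2E,4E,6E,8E,10E,12E)-2,7,11-trimethyl-13-[(1R)-2,6,6-trimethylcyclohex-2-en-1-yl]trideca-2,4,6,8,10,12-hexaenal | O=C/C(C)=C/C=C/C=C(C)/C=C/C=C(C)/C=C/[C@H]1C(C)=CCCC1(C)C | intermediate
24 | (2E,6E)-1-bromo-3,7,11-trimethyldodeca-2,6,10-triene | CC(C)=CCC/C(C)=C/CC/C(C)=C/CBr | starting material
25 | triphenylphosphine | c1ccc(cc1)P(c1ccccc1)c1ccccc1 | starting material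
26 | [(2E,6E)-3,7,11-trimethyldodeca-2,6,10-trien-1-yl]triphenylphosphonium bromide | CC(C)=CCC/C(C)=C/CC/C(C)=C/C[P+](c1ccccc1)(c1ccccc1)c1ccccc1.[Br-] | intermediate
27 | [(2E,6E)-3,7,11-trimethyldodeca-2,6,10-trien-1-ylidene]triphenyl-λ5-phosphane | CC(C)=CCC/C(C)=C/CC/C(C)=C/C=P(c1ccccc1)(c1ccccc1)c1ccccc1 | intermediate
28 | (6R)-7′,8′-dihydro-ε,ψ-carotene (α-zeacarotene) | CC(C)=CCC/C(C)=C/CC/C(C)=C/C=C/C(C)=C/C=C/C=C(C)/C=C/C=C(C)/C=C/[C@H]1C(C)=CCCC1(C)C | target

**Step count.** Total: 15 steps. Longest linear sequence: 14 steps (steps 1–13, then 15); step 14 is a one-step side branch.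

**Steps most likely to fail**

Step 7 (proposed new method). Three processes may defeat it: intramolecular hydrogen transfer to the C2 radical before it is trapped, proton transfer to the ylide before olefination (leaving a saturated phosphonium salt), and base-induced epimerisation at C6. The fallback uses known chemistry only and forms the two ring bonds in separate operations. It sets out from 10 and comes back at 14. Iododecarboxylation (PhI(OAc)2, I2, hν, benzene) would give (3S)-3-[(benzyloxy)methyl]-5-iodo-4,4-dimethylpentan-2-one F1. Keck radical allylation (allyltributylstannane, AIBN, benzene, 80 °C) would form C2–C3 and give (3S)-3-[(benzyloxy)methyl]-4,4-dimethyloct-7-en-2-one F2. Wittig methylenation of the ketone (Ph3P=CH2, THF, 0 °C) would give ({[(2S)-3,3-dimethyl-2-(prop-1-en-2-yl)hept-6-en-1-yl]oxy}methyl)benzene F3. Ring-closing metathesis (second-generation Grubbs catalyst, CH2Cl2, 40 °C) would then form C4=C5 with loss of ethene and deliver 14.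

Step 3. The neopentyl-type enolate may alkylate too slowly with the bulky chloromethyl ether, so that enolate decomposition and Lewis-acid attack on the tert-butyl ester compete. The fallback sets out from 5 and comes back at 7. It uses the smaller formaldehyde-derived oxocarbenium electrophile (TiCl4, i-Pr2NEt, then s-trioxane/TiCl4, CH2Cl2, 0 °C) in an aldol-type hydroxymethylation with the same facial sense. This would give tert-butyl (4S)-5-[(4R)-4-benzyl-2-oxo-1,3-oxazolidin-3-yl]-4-(hydroxymethyl)-3,3-dimethyl-5-oxopentanoate F4, which would be O-benzylated under non-basic conditions (benzyl 2,2,2-trichloroacetimidate, cat. TfOH, CH2Cl2/cyclohexane, 0 °C) to give 7.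

Step 10. Olefination of the hindered aldehyde may be slow enough that thermal or ylide-mediated enolisation erodes C6 or moves the ring alkene into conjugation. The fallback sets out from 16 and comes back at 18. Low-temperature aldol addition of the lithium enolate of acetone (LDA, acetone, THF, −78 °C) removes the acidic aldehyde at once and would give 4-hydroxy-4-[(1R)-2,6,6-trimethylcyclohex-2-en-1-yl]butan-2-one F5 as a carbinol epimer mixture. Mesylation (MsCl, Et3N, CH2Cl2, 0 °C) would give 3-oxo-1-[(1R)-2,6,6-trimethylcyclohex-2-en-1-yl]butyl methanesulfonate F6, and E1cB elimination with DBU would give the (E)-enone 18.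

Further compounds

F1 | step 7 | (3S)-3-[(benzyloxy)methyl]-5-iodo-4,4-dimethylpentan-2-one | CC(=O)[C@H](COCc1ccccc1)C(C)(C)CI
F2 | step 7 | (3S)-3-[(benzyloxy)methyl]-4,4-dimethyloct-7-en-2-one | CC(=O)[C@H](COCc1ccccc1)C(C)(C)CCC=C
F3 | step 7 | ({[(2S)-3,3-dimethyl-2-(prop-1-en-2-yl)hept-6-en-1-yl]oxy}methyl)benzene | C=C(C)[C@H](COCc1ccccc1)C(C)(C)CCC=C
F4 | step 3 | tert-butyl (4S)-5-[(4R)-4-benzyl-2-oxo-1,3-oxazolidin-3-yl]-4-(hydroxymethyl)-3,3-dimethyl-5-oxopentanoate | CC(C)(C)OC(=O)CC(C)(C)[C@@H](CO)C(=O)N1[C@H](Cc2ccccc2)COC1=O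
F5 | step 10 | 4-hydroxy-4-[(1R)-2,6,6-trimethylcyclohex-2-en-1-yl]butan-2-one | CC(=O)CC(O)[C@H]1C(C)=CCCC1(C)C
F6 | step 10 | 3-oxo-1-[(1R)-2,6,6-trimethylcyclohex-2-en-1-yl]butyl methanesulfonate | CC(=O)CC(OS(C)(=O)=O)[C@H]1C(C)=CCCC1(C)C
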